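**Strategy.** The cyclohexene ring (C1–C6; C1 carries C7H2OAr, C2 the methyl, C5 the ester oxygen, C6 the gem-dimethyl group) is cut at C4–C5. The unit C5(O)–C4H2–C3H=C2 is a homoallylic alcohol, the retron of a carbonyl allylation. A chromium-mediated, ligand-controlled intramolecular Nozaki–Hiyama–Kishi allylation turns the electrophilic allylic bromide carbon C4 into a nucleophile and, in one operation, forms C4–C5, closes the six-membered ring and sets the C5 carbinol centre. The exocyclic C1=C7 alkene remains as the handle for C1. The precursor is the achiral open-chain (Z)-6-bromo-2,2,4-trimethyl-3-methylidenehex-4-enal, a non-enolisable neopentyl aldehyde tethered through C6 and a 2,3-disubstituted diene to the (Z)-allylic bromide.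

Key step: step 9

Remark on the structure: the target has C5 = R and C1 = S, with the C5 oxygen and C7 cis on the ring, and an (R)-acyl stereocentre. Atom labels C1–C7 follow the ring numbering above, not the locants of the systematic names.

Assumption: the sense of induction of the chromium ligand in this intramolecular mode cannot be read from intermolecular models, so the ligand antipode that leads to (R)-16 is to be fixed by a pilot run with both antipodes.

Step 1
Reactants: 1 but-2-yn-1-ol
Product: 3 (Z)-3-iodobut-2-en-1-ol, via cyclic alkenylalanate 2 (not isolated)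
Conditions: NaAlH2(OCH2CH2OCH3)2, THF, 0 °C to rt; then I2, THF, −78 to 0 °C
Reagents that add atoms: iodine, II
Why: Alkoxide-directed trans-hydroalumination of the propargylic alcohol puts hydride on the carbinol-side alkyne carbon and aluminium on the methyl-bearing carbon inside a five-membered alanate, and iodinolysis of the C–Al bond with retention should give the (Z)-iodoalkene with iodine cis to CH2OH.

Step 2
Reactants: 3 (Z)-3-iodobut-2-en-1-ol
Product: 4 (Z)-tert-butyl[(3-iodobut-2-en-1-yl)oxy]dimethylsilane
Conditions: TBSCl, imidazole, DMF, rt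
Reagents that add atoms: tert-butyldimethylsilyl chloride, CC(C)(C)[Si](C)(C)Cl
Why: Imidazole-promoted silylation of the primary allylic alcohol masks the acidic OH before the lithiation.

Step 3
Reactants: 4 (Z)-tert-butyl[(3-iodobut-2-en-1-yl)oxy]dimethylsilane; 5 methyl 2,2-dimethyl-3-oxobutanoate
Product: 7 methyl (Z)-6-(tert-butyldimethylsilyloxy)-3-hydroxy-2,2,3,4-tetramethylhex-4-enoate (racemic), via alkenyllithium 6 (not isolated)
Conditions: t-BuLi (2 equiv), Et2O, −78 °C; then 5, −78 °C; AcOH, −78 °C
Reagents that add atoms: none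
Why: Iodine–lithium exchange with t-BuLi keeps the alkene geometry and the alkenyllithium should add 1,2 to the methyl ketone, which is more electrophilic than the pivalate-like ester, while the acid quench at −78 °C protects the aldolate from retro-aldol cleavage; the new carbinol centre is racemic and disappears in step 4.

Step 4
Reactants: 7 methyl (Z)-6-(tert-butyldimethylsilyloxy)-3-hydroxy-2,2,3,4-tetramethylhex-4-enoate
Product: 8 methyl (Z)-6-(tert-butyldimethylsilyloxy)-2,2,4-trimethyl-3-methylidenehex-4-enoate
Conditions: Burgess reagent (MeO2CN–SO2–NEt3 inner salt), toluene, 50 °C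
Reagents that add atoms: none
Why: Burgess dehydration (syn-elimination of the tertiary sulfamate) can remove a hydrogen only from the carbinol methyl group, because the other two neighbours are a quaternary and an sp2 carbon, so only the C1=C7 methylidene can form and the neutral conditions leave the (Z)-alkene and the silyl ether alone.

Step 5
Reactants: 8 methyl (Z)-6-(tert-butyldimethylsilyloxy)-2,2,4-trimethyl-3-methylidenehex-4-enoate
Product: 9 (Z)-6-(tert-butyldimethylsilyloxy)-2,2,4-trimethyl-3-methylidenehex-4-en-1-ol
Conditions: i-Bu2AlH, CH2Cl2, −78 to 0 °C; aq. KNaC4H4O6 work-up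
Reagents that add atoms: none
Why: Hydride reduction of the hindered ester with excess i-Bu2AlH should give the neopentyl alcohol and leaves the diene and the silyl ether untouched.

Step 6
Reactants: 9 (Z)-6-(tert-butyldimethylsilyloxy)-2,2,4-trimethyl-3-methylidenehex-4-en-1-ol
Product: 10 (Z)-6-(tert-butyldimethylsilyloxy)-2,2,4-trimethyl-3-methylidenehex-4-enal
Conditions: Dess–Martin periodinane, pyridine, CH2Cl2, 0 °C to rt
Reagents that add atoms: none
Why: Dess–Martin oxidation of the primary alcohol stops at the aldehyde, which has no α-hydrogen and cannot enolise, and the pyridine buffer protects the silyl ether and the diene from acetic acid.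

Step 7
Reactants: 10 (Z)-6-(tert-butyldimethylsilyloxy)-2,2,4-trimethyl-3-methylidenehex-4-enal
Product: 11 (Z)-6-hydroxy-2,2,4-trimethyl-3-methylidenehex-4-enal
Conditions: HF·pyridine, pyridine, THF, 0 °C to rt
Reagents that add atoms: none
Why: Fluoride-induced desilylation with buffered HF·pyridine frees the primary allylic alcohol under conditions that the aldehyde and the diene tolerate.

Step 8
Reactants: 11 (Z)-6-hydroxy-2,2,4-trimethyl-3-methylidenehex-4-enal
Product: 13 (Z)-6-bromo-2,2,4-trimethyl-3-methylidenehex-4-enal, via allylic mesylate 12 (not isolated)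
Conditions: Ms2O, Et3N, CH2Cl2, −40 °C; then LiBr, THF, −40 to 0 °C
Reagents that add atoms: lithium bromide, [Li+].[Br-]
Why: Mesylation followed by SN2 displacement with bromide at low temperature is the mild two-stage way to a primary allylic bromide; chloride-free Ms2O avoids a competing allylic chloride, the non-enolisable aldehyde is inert, and the bromide is to be used at once.

Step 9
Reactants: 13 (Z)-6-bromo-2,2,4-trimethyl-3-methylidenehex-4-enal
Product: 16 (R)-2,2,4-trimethyl-3-methylidenecyclohex-4-en-1-ol, via allylchromium species 14 (not isolated), via trimethylsilyl ether 15 (not isolated)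
Conditions: CrCl2 (15 mol %), valinol-derived N-[2-(4-isopropyl-4,5-dihydrooxazol-2-yl)-6-methylphenyl]methanesulfonamide (single antipode, 17 mol %), Et3N, Mn, Me3SiCl, THF, rt, syringe-pump addition of 13 (final about 0.01 M); then K2CO3, MeOH, rt
Reagents that add atoms: none
Why: Two single-electron transfers from divalent chromium (regenerated from trivalent chromium by Mn) convert the C4–Br bond into a ligand-bound allyl species of trivalent chromium, which can shift between C4 and C2 and so should also correct any erosion of alkene geometry; the aldehyde oxygen binds chromium, C4 adds to C5, and Me3SiCl silylates the chromium alkoxide to release the catalyst. The closest known reaction is the catalytic enantioselective Nozaki–Hiyama–Kishi allylation of aldehydes, here in its less common intramolecular form in which the halide-bearing terminus becomes a ring carbon. The ring closes in the 6-exo-trig mode, with the carbonyl oxygen outside the new C1–C6 ring. The only new stereocentre, C5, is set by the chiral oxazoline–sulfonamide ligand on chromium, which has to direct C4 to the Re face of the aldehyde because the substrate is achiral. The step needs bonding through C4 and not through C2 or C7 of the pentadienyl-type metal species, which ring size secures (C2 or C7 would give cyclobutanes), and ring closure instead of intermolecular coupling, which slow addition at high dilution and the gem-dimethyl group at C6 favour; the aldehyde has no α-hydrogen, so enolisation and aldol reactions cannot compete.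

Step 10
Reactants: 16 (R)-2,2,4-trimethyl-3-methylidenecyclohex-4-en-1-ol; 17 (R)-2-methylbutanoic acid
Product: 18 (R)-2,2,4-trimethyl-3-methylidenecyclohex-4-en-1-yl (R)-2-methylbutanoate
Conditions: DCC, DMAP, CH2Cl2, 0 °C to rt
Reagents that add atoms: none
Why: Steglich esterification (DCC activation, DMAP acyl transfer) should acylate the hindered alcohol without touching C5, a simple α-alkyl acid is not expected to epimerise under these conditions, and the ester that the target needs anyway serves as the protecting group for the C5 oxygen in the next two steps.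

Step 11
Reactants: 18 (R)-2,2,4-trimethyl-3-methylidenecyclohex-4-en-1-yl (R)-2-methylbutanoate
Product: 20 (1R,3S)-3-(hydroxymethyl)-2,2,4-trimethylcyclohex-4-en-1-yl (R)-2-methylbutanoate, via alkylborane 19 (not isolated)
Conditions: 9-BBN, THF, 0 °C to rt; then 30% H2O2, aq. NaOAc, 0 °C to rt
Reagents that add atoms: hydrogen peroxide, OO
Why: 9-BBN hydroborates the 1,1-disubstituted C1=C7 alkene (boron to C7, hydrogen to C1, syn addition) far faster than the trisubstituted ring alkene or the ester; hydrogen should reach C1 on the face anti to the pseudoaxial C6 methyl in the half-chair with pseudoequatorial C5 ester, the other half-chair being shielded on both faces by that methyl and by the axial C5 oxygen substituent, so that C7 ends cis to the C5 oxygen (C1 = S), and buffered peroxide oxidation replaces boron by OH with retention without hydrolysing the ester.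

Step 12
Reactants: 20 (1R,3S)-3-(hydroxymethyl)-2,2,4-trimethylcyclohex-4-en-1-yl (R)-2-methylbutanoate; 21 umbelliferone
Product: 22 (1R,3S)-2,2,4-trimethyl-3-{[(2-oxo-2H-chromen-7-yl)oxy]methyl}cyclohex-4-en-1-yl (R)-2-methylbutanoate
Conditions: PPh3, DIAD, THF, 0 °C to rt
Reagents that add atoms: none
Why: Mitsunobu etherification: the phenol (pKa about 8) protonates the PPh3–DIAD betaine and its anion displaces the primary alkoxyphosphonium at C7 by SN2, a centre that is not stereogenic, under neutral conditions that leave both ring stereocentres and the ester unchanged.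

**Compound list**

1 | but-2-yn-1-ol | CC#CCO | starting material
2 | sodium 2,2-bis(2-methoxyethoxy)-3-methyl-2,5-dihydro-1,2-oxaaluminol-2-uide (cyclic alkenylalanate, formed in the flask) | CC1=CCO[Al-]1(OCCOC)OCCOC.[Na+] | intermediate
3 | (Z)-3-iodobut-2-en-1-ol | C/C(I)=C/CO | intermediate
4 | (Z)-tert-butyl[(3-iodobut-2-en-1-yl)oxy]dimethylsilane | C/C(I)=C/CO[Si](C)(C)C(C)(C)C | intermediate
5 | methyl 2,2-dimethyl-3-oxobutanoate | COC(=O)C(C)(C)C(C)=O | starting material
6 | [4-(tert-butyldimethylsilyloxy)but-2-en-2-yl]lithium, Li cis to CH2OSi (formally E because Li ranks below CH3; formed in the flask) | C/C([Li])=C/CO[Si](C)(C)C(C)(C)C | intermediate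
7 | methyl (Z)-6-(tert-butyldimethylsilyloxy)-3-hydroxy-2,2,3,4-tetramethylhex-4-enoate, racemic at the carbinol carbon | COC(=O)C(C)(C)C(C)(O)/C(C)=C\CO[Si](C)(C)C(C)(C)C | intermediate
8 | methyl (Z)-6-(tert-butyldimethylsilyloxy)-2,2,4-trimethyl-3-methylidenehex-4-enoate | COC(=O)C(C)(C)C(=C)/C(C)=C\CO[Si](C)(C)C(C)(C)C | intermediate
9 | (Z)-6-(tert-butyldimethylsilyloxy)-2,2,4-trimethyl-3-methylidenehex-4-en-1-ol | OCC(C)(C)C(=C)/C(C)=C\CO[Si](C)(C)C(C)(C)C | intermediate
10 | (Z)-6-(tert-butyldimethylsilyloxy)-2,2,4-trimethyl-3-methylidenehex-4-enal | O=CC(C)(C)C(=C)/C(C)=C\CO[Si](C)(C)C(C)(C)C | intermediate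
11 | (Z)-6-hydroxy-2,2,4-trimethyl-3-methylidenehex-4-enal | O=CC(C)(C)C(=C)/C(C)=C\CO | intermediate
12 | (Z)-3,5,5-trimethyl-4-methylidene-6-oxohex-2-en-1-yl methanesulfonate (formed in the flask) | O=CC(C)(C)C(=C)/C(C)=C\COS(C)(=O)=O | intermediate
13 | (Z)-6-bromo-2,2,4-trimethyl-3-methylidenehex-4-enal (precursor of the key step) | O=CC(C)(C)C(=C)/C(C)=C\CBr | intermediate
14 | [(Z)-3,5,5-trimethyl-4-methylidene-6-oxohex-2-en-1-yl]chromium dichloride, allyl species of trivalent chromium drawn without its chiral ligand (formed in the flask) | O=CC(C)(C)C(=C)/C(C)=C\C[Cr](Cl)Cl | intermediate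
15 | trimethyl{[(1R)-2,2,4-trimethyl-3-methylidenecyclohex-4-en-1-yl]oxy}silane (formed in the flask) | C[Si](C)(C)O[C@@H]1CC=C(C)C(=C)C1(C)C | intermediate
16 | (R)-2,2,4-trimethyl-3-methylidenecyclohex-4-en-1-ol (product of the key step) | O[C@@H]1CC=C(C)C(=C)C1(C)C | intermediate
17 | (R)-2-methylbutanoic acid | CC[C@@H](C)C(=O)O | starting material
18 | (R)-2,2,4-trimethyl-3-methylidenecyclohex-4-en-1-yl (R)-2-methylbutanoate | CC[C@@H](C)C(=O)O[C@@H]1CC=C(C)C(=C)C1(C)C | intermediate
19 | (1R,3S)-3-[(9-borabicyclo[3.3.1]nonan-9-yl)methyl]-2,2,4-trimethylcyclohex-4-en-1-yl (R)-2-methylbutanoate (formed in the flask) | CC[C@@H](C)C(=O)O[C@@H]1CC=C(C)[C@H](CB2C3CCCC2CCC3)C1(C)C | intermediate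
20 | (1R,3S)-3-(hydroxymethyl)-2,2,4-trimethylcyclohex-4-en-1-yl (R)-2-methylbutanoate | CC[C@@H](C)C(=O)O[C@@H]1CC=C(C)[C@H](CO)C1(C)C | intermediate
21 | umbelliferone (7-hydroxy-2H-chromen-2-one) | Oc1ccc2ccc(=O)oc2c1 | starting material
22 | (1R,3S)-2,2,4-trimethyl-3-{[(2-oxo-2H-chromen-7-yl)oxy]methyl}cyclohex-4-en-1-yl (R)-2-methylbutanoate, CNP0199249.1 | CC[C@@H](C)C(=O)O[C@@H]1CC=C(C)[C@H](COc2ccc3ccc(=O)oc3c2)C1(C)C | target

**Step count and risk**

Total step count: 12. Longest linear sequence: 12 steps (1 to 22); compounds 5, 17 and 21 enter as purchased materials.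

Steps most likely to fail:

1. Step 9. The tether, not the open approach on which the ligand was developed, dictates how the aldehyde meets the chromium-bound allyl unit, so enantiofacial discrimination may be poor; intermolecular coupling through C2 or C7 may also compete with ring closure. Fallback, from 13 back to 16: the ring is closed without ligand (CrCl2, 3 equiv, THF, rt, high dilution) to racemic 2,2,4-trimethyl-3-methylidenecyclohex-4-en-1-ol F1. This is esterified with (S)-2-methoxy-2-phenylacetic acid (DCC, DMAP, CH2Cl2). The diastereomeric esters are separated by chromatography into (R)-2,2,4-trimethyl-3-methylidenecyclohex-4-en-1-yl (S)-2-methoxy-2-phenylacetate F2 and its (1S)-diastereomer F3, which is discarded. Saponification of F2 (LiOH, THF/MeOH/H2O) returns to 16.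

2. Step 11. Hydrogen may be delivered to the wrong face of C1 if the half-chair with axial C5 oxygen reacts, and the acyl group may migrate or be lost during oxidation. Fallback, from 16 to 22, with a bulkier temporary group that shields its own face more strongly and with the ester introduced last:
   - 16 is silylated (TBSOTf, 2,6-lutidine, CH2Cl2, 0 °C) to tert-butyldimethyl{[(1R)-2,2,4-trimethyl-3-methylidenecyclohex-4-en-1-yl]oxy}silane F4.
   - Hydroboration–oxidation (9-BBN, THF; H2O2, NaOH) should give [(1S,5R)-5-(tert-butyldimethylsilyloxy)-2,6,6-trimethylcyclohex-2-en-1-yl]methanol F5.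
   - Mitsunobu reaction with 21 (PPh3, DIAD, THF) gives 7-{[(1S,5R)-5-(tert-butyldimethylsilyloxy)-2,6,6-trimethylcyclohex-2-en-1-yl]methoxy}-2H-chromen-2-one F6.
   - Desilylation (HF·pyridine, THF, rt to 40 °C) gives 7-{[(1S,5R)-5-hydroxy-2,6,6-trimethylcyclohex-2-en-1-yl]methoxy}-2H-chromen-2-one F7.
   - Esterification of F7 with 17 (DCC, DMAP, CH2Cl2) gives 22.

3. Step 12. SN2 displacement at the β-branched C7 may be slow, and the alkoxyphosphonium may instead eliminate back to the exocyclic diene. Fallback, from 20 to 22: the aryl–oxygen bond is formed instead of the C7–oxygen bond by palladium-catalysed C–O coupling of 20 with commercial 7-bromo-2H-chromen-2-one ([Pd(allyl)Cl]2, RockPhos, Cs2CO3, toluene, 90 °C). This gives 22 directly and makes no new intermediate.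

Further compounds

F1 | step 9 | racemic 2,2,4-trimethyl-3-methylidenecyclohex-4-en-1-ol | OC1CC=C(C)C(=C)C1(C)C
F2 | step 9 | (R)-2,2,4-trimethyl-3-methylidenecyclohex-4-en-1-yl (S)-2-methoxy-2-phenylacetate | CO[C@@H](c1ccccc1)C(=O)O[C@@H]1CC=C(C)C(=C)C1(C)C
F3 | step 9 | (S)-2,2,4-trimethyl-3-methylidenecyclohex-4-en-1-yl (S)-2-methoxy-2-phenylacetate | CO[C@@H](c1ccccc1)C(=O)O[C@H]1CC=C(C)C(=C)C1(C)C
F4 | step 11 | tert-butyldimethyl{[(1R)-2,2,4-trimethyl-3-methylidenecyclohex-4-en-1-yl]oxy}silane | CC(C)(C)[Si](C)(C)O[C@@H]1CC=C(C)C(=C)C1(C)C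
F5 | step 11 | [(1S,5R)-5-(tert-butyldimethylsilyloxy)-2,6,6-trimethylcyclohex-2-en-1-yl]methanol | CC(C)(C)[Si](C)(C)O[C@@H]1CC=C(C)[C@H](CO)C1(C)C
F6 | step 11 | 7-{[(1S,5R)-5-(tert-butyldimethylsilyloxy)-2,6,6-trimethylcyclohex-2-en-1-yl]methoxy}-2H-chromen-2-one | CC(C)(C)[Si](C)(C)O[C@@H]1CC=C(C)[C@H](COc2ccc3ccc(=O)oc3c2)C1(C)C
F7 | step 11 | 7-{[(1S,5R)-5-hydroxy-2,6,6-trimethylcyclohex-2-en-1-yl]methoxy}-2H-chromen-2-one | O[C@@H]1CC=C(C)[C@H](COc2ccc3ccc(=O)oc3c2)C1(C)C
F0 | step 12 | none | none
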